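The numbers in the tables stem from a simulated flask with made-up constants; noise was put on by code.

Count the Q against the L it meets.

| flask | L | Q | remark | time |
|---|---|---|---|---|
| oak | 0.27 M (in portions, 3) | 0.20 M | run made earlier; portions every 25 s |  |
| ash | 0.42 M (in portions, 3) | 0.20 M | run made earlier; portions every 25 s |  |
| birch | 0.19 M (in portions, 3) | 0.10 M | run made earlier; portions every 25 s |  |
| alpha | 0.19 M (in portions, 3) | 0.200 M | the portions of L follow each other after 25 s, the first at the start | 2.0 min |
| gamma | 0.19 M | 0.200 M | everything together at the start | 2.0 min |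

| run | time / min | X / % | L / % |
|---|---|---|---|
| oak | 0.200 | 4.8 | 8.8 |
| oak | 0.417 | 12.0 | 2.6 |
| oak | 1.00 | 14.9 | 48.4 |
| oak | 2.50 | 15.7 | 28.6 |
| ash | 0.667 | 8.5 | 32.5 |
| ash | 1.33 | 9.3 | 52.0 |
| ash | 2.00 | 7.0 | 45.3 |
| ash | 2.50 | 7.9 | 38.5 |
| birch | 0.667 | 5.6 | 32.3 |
| birch | 1.33 | 8.7 | 54.3 |
| birch | 2.00 | 7.4 | 47.8 |
| birch | 2.50 | 7.1 | 42.7 |

(readings scatter by 1 percentage point)



1. which one finishes higher in amount of X, in percent of the L charged ("neither" within 2 percentage points) (alpha / gamma / neither)
2. amount of X at the end, in percent of the L charged, alpha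
3. amount of X at the end, in percent of the L charged, gamma

L takes 3 Q on its way to X, so I set two amounts side by side: the Q charged, and 3 times the L that Q first meets. For alpha's first portion this ratio was 1.05, and I called it the cover. I counted portions separately because the oak readings showed L down from 33.3% to 2.6% of the charge at 0.417 min, just before the second portion. Gamma's cover was smaller than alpha's, 0.351. With 0.200 M of Q against 0.570 M needed, Q was the limiting reagent, so X in either flask had a ceiling of 35.1%.

Oak, with cover 0.741, stood at 15.7% in its last reading, or 63.6% of its ceiling. Birch, with cover 0.526, read 40.5% of its own at its last reading. I took oak's share over for alpha, which gave 22.3%, and birch's for gamma, which gave 14.2%. Birch had gamma's L, but ash, with cover 0.476, read 49.8% of its ceiling, so my gamma figure was rough. So I expected alpha to finish higher than gamma.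

The forecast also chose alpha, with 21% and 9.5%. For gamma it argued: “A statistical distribution gives about 11% X, and scrambling trims this to about 9%.” My gamma figure stood higher than that.

The flasks gave 22.9% in alpha and 15.5% in gamma, so alpha finished higher.

    E + Q → Z + X (k = 4.93 M⁻¹ s⁻¹)
    E → G (k = 0.00377 s⁻¹)
    Z + L → J (k = 0.0408 M⁻¹ s⁻¹)
    D + Q → Z + E (k = 0.305 M⁻¹ s⁻¹)
    L + Q → Z + D (k = 0.756 M⁻¹ s⁻¹)

Alpha thus kept 65.2% of its ceiling and gamma 44.2%. A neighbour of alpha took 0.50 M of Q, with the L and its portions unchanged. Its first-portion cover was 2.63, and its ceiling for X was 87.7%. It ended with 0.39% of its L and 4.9% of its Q left. Its X stood at 78.1%, which was 89.1% of that ceiling.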